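**Plan**

Numbering: indene numbering of the target (C1 CHMe, C2 C=O, C3 CHEt, C3a, C4 bearing CO2H, C5 bearing styryl, C6=C7, C7a); ring A is the cyclopentanone, ring B the cyclohexene.
Cuts: the ester O–CH3 and C1–CH3 last; then ring B at C7–C7a and C4–C5 together, giving a cyclopentenone malonic half ester and a 1-boryl-1,3-dienyl carbinol; the enone comes from a 4-acetoxycyclopentenol and an ethylmalonate, the diene from benzaldehyde and two molecules of 1-butyne.
Feature used: C7a is β to the ring A ketone (acceptor for the alkenyl carbon C7), C4 is the α-carbon of the carboxyl (an enolate once a second carboxyl on it leaves as CO2), and C5 is the inner end of the allyl unit C5–CH=CH–Ph, which survives as the styryl group.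
Forward: ring A is functionalised first; the diene is made by hydroalumination–iodination, alkyne diboration and a site-selective Suzuki–Miyaura coupling; ring B is closed in one flask by rhodium-catalysed conjugate alkenylation followed by palladium-catalysed decarboxylative allylation; C1 methylation and ester cleavage finish.
Stereochemistry: C3a from (1S,4R)-cis-4-acetoxycyclopent-2-en-1-ol; C7a by anti addition to the enone; C4 by allylic strain in the enolate and C5 in the ring closure, where the mixtures at the malonate and carbinol carbons converge; C1 and C3 by equilibration α to the ketone.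

Key step: step 10

Remark: 2 is racemic, 4 to 7 are mixtures of epimers at the malonate carbon and 10, 11, 14 and 15 are racemic or epimeric at the carbinol carbon; these centres are left unassigned in the SMILES because both become trigonal in step 10.

**Route**

Step 1
Reactants: 1 tert-butyl methyl malonate
Product: 2 1-tert-butyl 3-methyl 2-ethylpropanedioate (racemic)
Conditions: NaH, THF, 0 °C; EtI, 0 °C to rt
Reagents that add atoms: iodoethane CCI
Why: malonic ester alkylation of the sodium enolate with a primary iodide; one equivalent of base limits dialkylation.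

Step 2
Reactants: 2 1-tert-butyl 3-methyl 2-ethylpropanedioate; 3 (1S,4R)-cis-4-acetoxycyclopent-2-en-1-ol
Product: 4 1-tert-butyl 3-methyl 2-ethyl-2-[(1R,4S)-4-hydroxycyclopent-2-en-1-yl]propanedioate (both epimers at C2)
Conditions: NaH, THF, 0 °C; then 3, Pd(PPh3)4 (5 mol %), rt to 50 °C
Reagents that add atoms: none
Why: Tsuji–Trost allylic alkylation; zerovalent palladium ionises the acetate with inversion and the malonate attacks the allyl terminus remote from the hydroxyl with a second inversion, so the cis 1,4 relationship is kept and the future C3a is set from the monoacetate.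

Step 3
Reactants: 4 1-tert-butyl 3-methyl 2-ethyl-2-[(1R,4S)-4-hydroxycyclopent-2-en-1-yl]propanedioate
Product: 5 1-tert-butyl 3-methyl 2-ethyl-2-[(1R)-4-oxocyclopent-2-en-1-yl]propanedioate
Conditions: MnO2, CH2Cl2, rt
Reagents that add atoms: none
Why: allylic alcohol oxidation with activated MnO2 should give the enone under neutral conditions that leave the γ stereocentre untouched.

Step 4
Reactants: 5 1-tert-butyl 3-methyl 2-ethyl-2-[(1R)-4-oxocyclopent-2-en-1-yl]propanedioate
Product: 6 1-tert-butyl 3-methyl 2-ethyl-2-[(1S,5R)-5-ethyl-4-oxocyclopent-2-en-1-yl]propanedioate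
Conditions: LiN(i-Pr)2, THF, −78 °C; EtI, DMPU, −78 to −20 °C
Reagents that add atoms: iodoethane CCI
Why: kinetic α′-enolate alkylation (the malonate carbon is quaternary and cannot enolise); the electrophile should enter anti to the bulky C4 substituent to give the trans product, which is also the more stable epimer at this enolisable centre.

Step 5
Reactants: 6 1-tert-butyl 3-methyl 2-ethyl-2-[(1S,5R)-5-ethyl-4-oxocyclopent-2-en-1-yl]propanedioate
Product: 7 2-[(1S,5R)-5-ethyl-4-oxocyclopent-2-en-1-yl]-2-(methoxycarbonyl)butanoic acid
Conditions: CF3CO2H, CH2Cl2, 0 °C to rt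
Reagents that add atoms: none
Why: acidolysis of the tert-butyl ester (loss of 2-methylpropene) should spare the methyl ester and the base-sensitive enone and unmask the carboxyl that later leaves as CO2.

Step 6
Reactants: 8 benzaldehyde; 9 1-butyne
Product: 10 1-phenylpent-2-yn-1-ol (racemic)
Conditions: n-BuLi, THF, −78 °C; then H2O
Reagents that add atoms: none
Why: addition of the lithium acetylide to the aldehyde (alkynylation); the carbinol centre needs no control because it is lost in step 10.

Step 7
Reactants: 10 1-phenylpent-2-yn-1-ol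
Product: 11 (Z)-3-iodo-1-phenylpent-2-en-1-ol
Conditions: NaAlH2(OCH2CH2OMe)2, THF, 0 °C to rt; then I2, −78 to 0 °C
Reagents that add atoms: iodine [I][I]
Why: hydroxyl-directed trans-hydroalumination of the propargylic alcohol should place aluminium on the distal alkyne carbon, cis to the carbinol carbon, and iodinolysis with retention gives the Z iodoalkene.

Step 8
Reactants: 9 1-butyne; 12 bis(pinacolato)diboron
Product: 13 (E)-1,2-bis(4,4,5,5-tetramethyl-1,3,2-dioxaborolan-2-yl)but-1-ene (the two boron atoms cis)
Conditions: Pt(PPh3)4 (3 mol %), DMF, 80 °C, sealed tube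
Reagents that add atoms: none
Why: platinum-catalysed syn diboration of a terminal alkyne should give the cis 1,2-diborylalkene.

Step 9
Reactants: 11 (Z)-3-iodo-1-phenylpent-2-en-1-ol; 13 (E)-1,2-bis(4,4,5,5-tetramethyl-1,3,2-dioxaborolan-2-yl)but-1-ene
Product: 14 (2Z,4E)-3-ethyl-1-phenyl-5-(4,4,5,5-tetramethyl-1,3,2-dioxaborolan-2-yl)hepta-2,4-dien-1-ol
Conditions: PdCl2(dppf) (5 mol %), K3PO4, dioxane–H2O (5:1), 40 °C
Reagents that add atoms: none
Why: Suzuki–Miyaura coupling with retention at both partners; the terminal C–B bond of the diborylalkene should transmetalate much faster than the internal hindered one, which survives as the alkenylboronate with boron cis to the new diene bond.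

Step 10
Reactants: 7 2-[(1S,5R)-5-ethyl-4-oxocyclopent-2-en-1-yl]-2-(methoxycarbonyl)butanoic acid; 14 (2Z,4E)-3-ethyl-1-phenyl-5-(4,4,5,5-tetramethyl-1,3,2-dioxaborolan-2-yl)hepta-2,4-dien-1-ol
Product: 16 methyl (3R,3aS,4S,5R,7aR)-3,4,5,7-tetraethyl-2-oxo-5-[(E)-2-phenylethenyl]-2,3,3a,4,5,7a-hexahydro-1H-indene-4-carboxylate, via conjugate adduct 15 (not isolated)
Conditions: [Rh(cod)OH]2 (3 mol %), Et3N, dioxane–H2O (10:1), 40 °C; then AcOH, Pd(PPh3)4 (10 mol %), 90 °C
Reagents that add atoms: none
Why: Proposed new method: the alkenylrhodium species formed from 14 by transmetalation should insert the enone of 7 (Hayashi–Miyaura conjugate addition) and so make C7–C7a, after which zerovalent palladium should ionise the dienylic carbinol of 15 with the help of its carboxylic acid, the malonate carboxylate should lose CO2, and the palladium ester enolate at C4 should bond to the allyl terminus C5. The closest known reactions are that conjugate addition, the palladium-catalysed decarboxylative allylic alkylation of allyl α,α-disubstituted malonates and the acid-promoted formation of π-allyl complexes from allylic alcohols; new are their relay in one flask on unprotected partners and bond formation at a fully substituted allyl terminus. Ring B closes in the 6-exo mode with respect to the allyl unit, whose two outer carbons remain as the E styryl group because the π-allyl keeps phenyl syn, whereas attack at the benzylic terminus would need an eight-membered ring. C7a is controlled by the malonyl group on the neighbouring ring carbon, anti to which the alkenyl group adds, so that the ring fusion is trans; C4 is controlled by allylic 1,3-strain, the enolate reacting with C3a–H eclipsing its double bond on the face that holds C7a, so that its ethyl group ends anti to C3a–H; C5 is controlled by the half-chair transition state, which should place the bulky palladium-bound allyl arm pseudoaxial and anti to that ethyl group. The step needs enolate formation at C4 only, in the presence of the ketone, and convergence of the epimers of 15: loss of CO2 makes the enolate at C4 without base, and the malonate and carbinol carbons both become trigonal, the π-allyl faces exchanging by π–σ–π and pentadienyl shifts while the slower decarboxylation is awaited.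

Step 11
Reactants: 16 methyl (3R,3aS,4S,5R,7aR)-3,4,5,7-tetraethyl-2-oxo-5-[(E)-2-phenylethenyl]-2,3,3a,4,5,7a-hexahydro-1H-indene-4-carboxylate
Product: 17 methyl (1R,3R,3aS,4S,5R,7aS)-3,4,5,7-tetraethyl-1-methyl-2-oxo-5-[(E)-2-phenylethenyl]-2,3,3a,4,5,7a-hexahydro-1H-indene-4-carboxylate
Conditions: LiN(i-Pr)2, THF, −78 °C; MeI, −78 to 0 °C
Reagents that add atoms: iodomethane CI
Why: kinetic enolisation at the C1 methylene (C3 is a hindered methine, the ester has no α-hydrogen) and enolate alkylation on the face opposite the C7a–C7 bond should give the trans methyl group; any cis epimer is corrected in step 12.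

Step 12
Reactants: 17 methyl (1R,3R,3aS,4S,5R,7aS)-3,4,5,7-tetraethyl-1-methyl-2-oxo-5-[(E)-2-phenylethenyl]-2,3,3a,4,5,7a-hexahydro-1H-indene-4-carboxylate
Product: 18 (1R,3R,3aS,4S,5R,7aS)-3,4,5,7-tetraethyl-1-methyl-2-oxo-5-[(E)-2-phenylethenyl]-2,3,3a,4,5,7a-hexahydro-1H-indene-4-carboxylic acid
Conditions: NaSEt, DMF, 80 °C; then aqueous HCl
Reagents that add atoms: none
Why: nucleophilic ester demethylation, SN2 attack of thiolate at the O-methyl carbon, avoids the shielded acyl carbon between two quaternary centres, and the basic medium should equilibrate C1 and C3 to the all-trans arrangement around ring A.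

**Compound list**

1 | tert-butyl methyl malonate | COC(=O)CC(=O)OC(C)(C)C | starting material
2 | 1-tert-butyl 3-methyl 2-ethylpropanedioate (racemic) | CCC(C(=O)OC)C(=O)OC(C)(C)C | intermediate
3 | (1S,4R)-cis-4-acetoxycyclopent-2-en-1-ol | CC(=O)O[C@H]1C=C[C@@H](O)C1 | starting material
4 | 1-tert-butyl 3-methyl 2-ethyl-2-[(1R,4S)-4-hydroxycyclopent-2-en-1-yl]propanedioate (epimers at C2) | CCC(C(=O)OC)(C(=O)OC(C)(C)C)[C@H]1C=C[C@@H](O)C1 | intermediate
5 | 1-tert-butyl 3-methyl 2-ethyl-2-[(1R)-4-oxocyclopent-2-en-1-yl]propanedioate (epimers at C2) | CCC(C(=O)OC)(C(=O)OC(C)(C)C)[C@H]1C=CC(=O)C1 | intermediate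
6 | 1-tert-butyl 3-methyl 2-ethyl-2-[(1S,5R)-5-ethyl-4-oxocyclopent-2-en-1-yl]propanedioate (epimers at C2) | CCC(C(=O)OC)(C(=O)OC(C)(C)C)[C@H]1C=CC(=O)[C@@H]1CC | intermediate
7 | 2-[(1S,5R)-5-ethyl-4-oxocyclopent-2-en-1-yl]-2-(methoxycarbonyl)butanoic acid (epimers at C2) | CCC(C(=O)OC)(C(=O)O)[C@H]1C=CC(=O)[C@@H]1CC | intermediate
8 | benzaldehyde | O=Cc1ccccc1 | starting material
9 | 1-butyne | CCC#C | starting material
10 | 1-phenylpent-2-yn-1-ol (racemic) | CCC#CC(O)c1ccccc1 | intermediate
11 | (Z)-3-iodo-1-phenylpent-2-en-1-ol (racemic) | CC/C(I)=C/C(O)c1ccccc1 | intermediate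
12 | bis(pinacolato)diboron | CC1(C)OB(OC1(C)C)B1OC(C)(C)C(C)(C)O1 | starting material
13 | (E)-1,2-bis(4,4,5,5-tetramethyl-1,3,2-dioxaborolan-2-yl)but-1-ene (boron atoms cis) | CC/C(B1OC(C)(C)C(C)(C)O1)=C/B1OC(C)(C)C(C)(C)O1 | intermediate
14 | (2Z,4E)-3-ethyl-1-phenyl-5-(4,4,5,5-tetramethyl-1,3,2-dioxaborolan-2-yl)hepta-2,4-dien-1-ol (racemic) | CC1(C)OB(OC1(C)C)/C(CC)=C\C(CC)=C/C(O)c1ccccc1 | intermediate
15 | 2-{(1S,2R,5R)-5-ethyl-2-[(3Z,5Z)-5-ethyl-7-hydroxy-7-phenylhepta-3,5-dien-3-yl]-4-oxocyclopentyl}-2-(methoxycarbonyl)butanoic acid (epimers at C2 of the acid and at the carbinol carbon) | OC(=O)C(CC)(C(=O)OC)[C@H]1[C@H](/C(CC)=C\C(CC)=C/C(O)c2ccccc2)CC(=O)[C@@H]1CC | intermediate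
16 | methyl (3R,3aS,4S,5R,7aR)-3,4,5,7-tetraethyl-2-oxo-5-[(E)-2-phenylethenyl]-2,3,3a,4,5,7a-hexahydro-1H-indene-4-carboxylate | CCC1=C[C@](/C=C/c2ccccc2)(CC)[C@@](CC)(C(=O)OC)[C@H]2[C@H]1CC(=O)[C@@H]2CC | intermediate
17 | methyl (1R,3R,3aS,4S,5R,7aS)-3,4,5,7-tetraethyl-1-methyl-2-oxo-5-[(E)-2-phenylethenyl]-2,3,3a,4,5,7a-hexahydro-1H-indene-4-carboxylate | CCC1=C[C@](/C=C/c2ccccc2)(CC)[C@@](CC)(C(=O)OC)[C@H]2[C@H]1[C@@H](C)C(=O)[C@@H]2CC | intermediate
18 | (1R,3R,3aS,4S,5R,7aS)-3,4,5,7-tetraethyl-1-methyl-2-oxo-5-[(E)-2-phenylethenyl]-2,3,3a,4,5,7a-hexahydro-1H-indene-4-carboxylic acid | CCC1=C[C@](/C=C/c2ccccc2)(CC)[C@@](CC)(C(=O)O)[C@H]2[C@H]1[C@@H](C)C(=O)[C@@H]2CC | target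

**Count and risks**

Total step count: 12. Longest linear sequence: 8 steps (steps 1, 2, 3, 4, 5, 10, 11, 12).

Steps most likely to fail:

Step 10 (Proposed new method). The palladium ester enolate may be protonated by water or acid after loss of CO2, before it closes on C5. In the first stage, the hindered enone may insert slowly into the alkenyl–rhodium bond while the carboxylate adds reversibly to its own enone. The fallback uses known chemistry and sets out from 15, obtained by running the rhodium-catalysed conjugate addition alone and isolating it. Yamaguchi lactonisation (2,4,6-trichlorobenzoyl chloride, Et3N, then DMAP, toluene, high dilution) should join its carboxyl and carbinol as the ten-membered allyl malonate lactone F1. Heating F1 with Pd(PPh3)4 in dry dioxane is then the classical decarboxylative allylic alkylation of an allyl α,α-disubstituted malonate, run without any proton source, and it comes back to the route at 16.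

Step 4. Iodoethane reacts slowly, so proton exchange between alkylated ketone and remaining enolate may cause polyalkylation and drift to the extended dienolate. The fallback sets out from 5: condensation with Me2NNH2 (AcOH cat.) to the N,N-dimethylhydrazone of 5 F2, α′-deprotonation with LiN(i-Pr)2 and ethylation of the aza-enolate with EtI to the N,N-dimethylhydrazone of 6 F3, then cleavage with CuCl2 in aqueous THF, which comes back to the route at 6.

Step 11. Over-methylation and loss of regiocontrol through enolate equilibration may occur. The fallback sets out from 16: Mannich-type α-methylenation with paraformaldehyde and N-methylanilinium trifluoroacetate (THF, reflux), which can only take place at the C1 methylene, should give the 1-methylidene ketone F4. Conjugate reduction of this exocyclic enone with [(Ph3P)CuH]6 comes back to the route at 17, and the C1 configuration is then settled by the equilibration in step 12.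

Further compounds
F1 | step 10 | ten-membered lactone formed between the carboxyl and the carbinol of 15 (methyl ester kept; epimers at the malonate and carbinol carbons) | O1C(=O)C(CC)(C(=O)OC)[C@H]2[C@H](/C(CC)=C\C(CC)=C/C1c3ccccc3)CC(=O)[C@@H]2CC
F2 | step 4 | N,N-dimethylhydrazone of 5 | CCC(C(=O)OC)(C(=O)OC(C)(C)C)[C@H]1C=CC(=NN(C)C)C1
F3 | step 4 | N,N-dimethylhydrazone of 6 | CCC(C(=O)OC)(C(=O)OC(C)(C)C)[C@H]1C=CC(=NN(C)C)[C@@H]1CC
F4 | step 11 | 1-methylidene derivative of 16 (exocyclic enone at C1) | CCC1=C[C@](/C=C/c2ccccc2)(CC)[C@@](CC)(C(=O)OC)[C@H]2[C@H]1C(=C)C(=O)[C@@H]2CC
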